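The isoflavone is cut through C4–C4a and O1–C2, back to an aryl 3-(dimethylamino)-2-arylacrylate of 3,5-bis(MOM)-4-prenylphenol. Ring A is a phloroglucinol whose prenyl carbon C6 sits para to C8a (the carbon bearing O1) between O5 and O7, so this phenol ester has a mirror plane and its two ortho C–H carbons are identical: either one becomes C4a. In one operation, ortho-lithiation triggers an O-to-C shift of the whole C2–C3(aryl)–C4 acyl unit, and the liberated phenol then closes the pyranone ring C by displacing dimethylamine. Only MOM removal remains.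

Key step: step 7

Remark: the target has no stereocentre and is achiral, so no enantioselective step is needed; the only stereo-descriptor on the route is the E enamine double bond of 11–13, which is consumed in step 7.

Step 1
Reactants: 1 phloroglucinol
Product: 2 3,5-bis(methoxymethoxy)phenol
Conditions: MOMCl (2 equiv), i-Pr2NEt, DMF, 0 °C to rt; chromatography
Reagents that add atoms: chloromethyl methyl ether, COCCl
Why: Base-mediated O-alkylation of the phenol with an α-chloro ether (Williamson-type acetal formation) should give the bis-acetal as the main component of a statistical mixture, separable from the recyclable mono- and tris-ethers.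

Step 2
Reactants: 2 3,5-bis(methoxymethoxy)phenol
Product: 3 [3,5-bis(methoxymethoxy)phenoxy]tri(propan-2-yl)silane
Conditions: TIPSCl, imidazole, DMF, rt
Reagents that add atoms: chlorotri(propan-2-yl)silane, CC(C)[Si](Cl)(C(C)C)C(C)C
Why: Imidazole-promoted silylation of the remaining phenol gives a bulky silyl ether that withstands butyllithium and, unlike an acetal, should not steer metalation to its own ortho positions.

Step 3
Reactants: 3 [3,5-bis(methoxymethoxy)phenoxy]tri(propan-2-yl)silane, 4 prenyl bromide (1-bromo-3-methylbut-2-ene)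
Product: 7 [3,5-bis(methoxymethoxy)-4-(3-methylbut-2-enyl)phenoxy]tri(propan-2-yl)silane, via aryllithium 5 (not isolated), via arylcopper 6 (not isolated)
Conditions: n-BuLi, THF, 0 °C; CuI, −40 °C; then 4, −40 °C to rt
Reagents that add atoms: none
Why: Directed ortho-metalation should remove the proton between the two chelating MOM acetals, and the derived arylcopper should couple with the allylic bromide at its primary carbon (SN2 allylation without allylic transposition).

Step 4
Reactants: 7 [3,5-bis(methoxymethoxy)-4-(3-methylbut-2-enyl)phenoxy]tri(propan-2-yl)silane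
Product: 8 3,5-bis(methoxymethoxy)-4-(3-methylbut-2-enyl)phenol
Conditions: TBAF, AcOH, THF, 0 °C to rt
Reagents that add atoms: none
Why: Fluoride-induced cleavage of the aryl silyl ether, buffered with acetic acid, should leave the MOM acetals and the alkene untouched.

Step 5
Reactants: 8 3,5-bis(methoxymethoxy)-4-(3-methylbut-2-enyl)phenol, 9 (2,3,4-trimethoxyphenyl)acetic acid
Product: 10 3,5-bis(methoxymethoxy)-4-(3-methylbut-2-enyl)phenyl 2-(2,3,4-trimethoxyphenyl)acetate
Conditions: EDC·HCl, DMAP (cat.), CH2Cl2, 0 °C to rt
Reagents that add atoms: none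
Why: Steglich esterification (carbodiimide activation with DMAP acyl transfer) acylates a phenol under near-neutral conditions that the acetals and the prenyl group tolerate.

Step 6
Reactants: 10 3,5-bis(methoxymethoxy)-4-(3-methylbut-2-enyl)phenyl 2-(2,3,4-trimethoxyphenyl)acetate
Product: 11 3,5-bis(methoxymethoxy)-4-(3-methylbut-2-enyl)phenyl (E)-3-(dimethylamino)-2-(2,3,4-trimethoxyphenyl)prop-2-enoate
Conditions: t-BuOCH(NMe2)2, toluene, 40–60 °C, N2 sweep
Reagents that add atoms: tert-butoxybis(dimethylamino)methane (Bredereck's reagent), CN(C)C(OC(C)(C)C)N(C)C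
Why: Aminomethylenation of an active methylene group by an aminal ester should work because the aryl- and aryloxycarbonyl-flanked CH2 is deprotonated by the released tert-butoxide, adds to the formamidinium ion and loses dimethylamine, and this reagent liberates no methoxide that could transesterify the aryl ester.

Step 7
Reactants: 11 3,5-bis(methoxymethoxy)-4-(3-methylbut-2-enyl)phenyl (E)-3-(dimethylamino)-2-(2,3,4-trimethoxyphenyl)prop-2-enoate
Product: 14 5,7-bis(methoxymethoxy)-6-(3-methylbut-2-enyl)-3-(2,3,4-trimethoxyphenyl)-4H-chromen-4-one, via ortho-lithiated ester 12 (not isolated), via hydroxyaryl enaminone 13 (not isolated)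
Conditions: LiTMP (from TMP, n-BuLi; 1.5 equiv), THF, −78 to 0 °C; then AcOH, THF, rt to 45 °C
Reagents that add atoms: none
Why: Proposed new method: LiTMP removes one of the two equivalent ring protons of 11, each lying between the acyloxy oxygen and a MOM ether and acidified and chelation-assisted by both, and aryllithium 12 adds to its own ester carbonyl; collapse of the four-membered tetrahedral adduct moves the acyl group from oxygen to carbon (C4–C4a) and leaves the lithium phenoxide of enaminone 13. The closest known reactions are the anionic ortho-Fries rearrangement of aryl carbamates and hindered aryl esters and, for the second stage, the closure of 2-hydroxyaryl enaminones to chromones as in the deoxybenzoin–amide acetal isoflavone synthesis; neither has been run from an aryl enamino ester. After protonation with acetic acid the phenol adds to the enaminone β-carbon (6-endo-trig oxa-Michael addition) and dimethylamine is eliminated, which forms O1–C2 and the pyranone ring. No stereocentre is created, and the E geometry of the enamine is irrelevant because that double bond is re-formed as C2=C3. The step needs chemoselectivity for ring metalation over attack on the acyl group: the acyl group is a vinylogous carbamate without α-hydrogen (poor electrophile, no enolate or ketene pathway), the base is hindered and non-nucleophilic at −78 °C, and deprotonation elsewhere (benzylic allylic CH2, enamine CH) is reversible and unproductive whereas the aryl anion is drained irreversibly by the acyl shift. Site selectivity is guaranteed by the mirror symmetry of ring A in 11, so either ortho carbon becomes C4a and the prenyl group ends up at C6.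

Step 8
Reactants: 14 5,7-bis(methoxymethoxy)-6-(3-methylbut-2-enyl)-3-(2,3,4-trimethoxyphenyl)-4H-chromen-4-one
Product: 15 5,7-dihydroxy-6-(3-methylbut-2-enyl)-3-(2,3,4-trimethoxyphenyl)-4H-chromen-4-one
Conditions: HCl (ca. 1 M) in MeOH, rt to 40 °C
Reagents that add atoms: none
Why: Acid-catalysed acetal exchange with methanol should remove both MOM groups as dimethoxymethane, and dilute acid near room temperature is chosen so that the prenyl alkene is not protonated and cyclised onto O5 or O7.

Compound list
1 | phloroglucinol (benzene-1,3,5-triol) | Oc1cc(O)cc(O)c1 | starting material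
2 | 3,5-bis(methoxymethoxy)phenol | COCOc1cc(O)cc(OCOC)c1 | intermediate
3 | [3,5-bis(methoxymethoxy)phenoxy]tri(propan-2-yl)silane | COCOc1cc(OCOC)cc(O[Si](C(C)C)(C(C)C)C(C)C)c1 | intermediate
4 | prenyl bromide (1-bromo-3-methylbut-2-ene) | CC(C)=CCBr | starting material
5 | [2,6-bis(methoxymethoxy)-4-{[tri(propan-2-yl)silyl]oxy}phenyl]lithium (not isolated) | [Li]c1c(OCOC)cc(O[Si](C(C)C)(C(C)C)C(C)C)cc1OCOC | intermediate
6 | [2,6-bis(methoxymethoxy)-4-{[tri(propan-2-yl)silyl]oxy}phenyl]copper (not isolated) | [Cu]c1c(OCOC)cc(O[Si](C(C)C)(C(C)C)C(C)C)cc1OCOC | intermediate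
7 | [3,5-bis(methoxymethoxy)-4-(3-methylbut-2-enyl)phenoxy]tri(propan-2-yl)silane | COCOc1cc(O[Si](C(C)C)(C(C)C)C(C)C)cc(OCOC)c1CC=C(C)C | intermediate
8 | 3,5-bis(methoxymethoxy)-4-(3-methylbut-2-enyl)phenol | COCOc1cc(O)cc(OCOC)c1CC=C(C)C | intermediate
9 | (2,3,4-trimethoxyphenyl)acetic acid | COc1ccc(CC(=O)O)c(OC)c1OC | starting material
10 | 3,5-bis(methoxymethoxy)-4-(3-methylbut-2-enyl)phenyl 2-(2,3,4-trimethoxyphenyl)acetate | COc1ccc(CC(=O)Oc2cc(OCOC)c(CC=C(C)C)c(OCOC)c2)c(OC)c1OC | intermediate
11 | 3,5-bis(methoxymethoxy)-4-(3-methylbut-2-enyl)phenyl (E)-3-(dimethylamino)-2-(2,3,4-trimethoxyphenyl)prop-2-enoate | CN(C)/C=C(\c1ccc(OC)c(OC)c1OC)C(=O)Oc1cc(OCOC)c(CC=C(C)C)c(OCOC)c1 | intermediate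
12 | 2-lithio-3,5-bis(methoxymethoxy)-4-(3-methylbut-2-enyl)phenyl (E)-3-(dimethylamino)-2-(2,3,4-trimethoxyphenyl)prop-2-enoate (lithium between the acyloxy oxygen and a MOM ether; not isolated) | CN(C)/C=C(\c1ccc(OC)c(OC)c1OC)C(=O)Oc1cc(OCOC)c(CC=C(C)C)c(OCOC)c1[Li] | intermediate
13 | (E)-3-(dimethylamino)-1-[6-hydroxy-2,4-bis(methoxymethoxy)-3-(3-methylbut-2-enyl)phenyl]-2-(2,3,4-trimethoxyphenyl)prop-2-en-1-one (formed as its lithium phenoxide and protonated in the quench; not isolated) | CN(C)/C=C(\c1ccc(OC)c(OC)c1OC)C(=O)c1c(O)cc(OCOC)c(CC=C(C)C)c1OCOC | intermediate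
14 | 5,7-bis(methoxymethoxy)-6-(3-methylbut-2-enyl)-3-(2,3,4-trimethoxyphenyl)-4H-chromen-4-one | COc1ccc(-c2coc3cc(OCOC)c(CC=C(C)C)c(OCOC)c3c2=O)c(OC)c1OC | intermediate
15 | 5,7-dihydroxy-6-(3-methylbut-2-enyl)-3-(2,3,4-trimethoxyphenyl)-4H-chromen-4-one | COc1ccc(-c2coc3cc(O)c(CC=C(C)C)c(O)c3c2=O)c(OC)c1OC | target

Total step count: 8
Longest linear sequence: 8 steps (1 to 15; 4 and 9 enter as purchased materials)

Steps most likely to fail

Step 7. What may go wrong: the amide base attacks or fragments the acyl group, or removes the benzylic allylic or enamine proton faster than the ring proton, or the aryllithium fails to capture the deactivated carbonyl, so no acyl shift occurs. The fallback uses known chemistry only and reaches the same enaminone through a stepwise deoxybenzoin route in which a differentiated phenol keeps the regiochemistry. It sets out from phenol 8 (with acid 9) and returns to the route at 14. Phenol 8 is protected with 3,4-dihydro-2H-pyran and PPTS in CH2Cl2 as the tetrahydropyranyl ether 2-[3,5-bis(methoxymethoxy)-4-(3-methylbut-2-enyl)phenoxy]oxane F1 (racemic at the acetal carbon). Acid 9 is converted with N,O-dimethylhydroxylamine hydrochloride, EDC and Et3N into the Weinreb amide N-methoxy-N-methyl-2-(2,3,4-trimethoxyphenyl)acetamide F2. n-BuLi in THF at 0 °C should metalate F1 between the THP and MOM acetals to give [2,4-bis(methoxymethoxy)-3-(3-methylbut-2-enyl)-6-(oxan-2-yloxy)phenyl]lithium F3, which is acylated by F2 at −78 °C to give 1-[2,4-bis(methoxymethoxy)-3-(3-methylbut-2-enyl)-6-(oxan-2-yloxy)phenyl]-2-(2,3,4-trimethoxyphenyl)ethan-1-one F4. PPTS in methanol should remove only the THP acetal and give 1-[6-hydroxy-2,4-bis(methoxymethoxy)-3-(3-methylbut-2-enyl)phenyl]-2-(2,3,4-trimethoxyphenyl)ethan-1-one F5. DMF dimethyl acetal in toluene at 80 °C then converts F5 through enaminone 13 into 14 (deoxybenzoin–amide acetal isoflavone synthesis).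

Step 6. What may go wrong: acyl transfer from the aryl ester to dimethylamine or tert-butoxide, or expulsion of the aryloxide from the ester enolate to a ketene, before the new C–C bond forms. The fallback separates enolate formation from amination, sets out from 10 and returns at 11. LiHMDS in THF at −78 °C should give the lithium enolate of 10, lithium 1-[3,5-bis(methoxymethoxy)-4-(3-methylbut-2-enyl)phenoxy]-2-(2,3,4-trimethoxyphenyl)ethen-1-olate F6. This is C-formylated at −78 °C in a crossed Claisen condensation with 2,2,2-trifluoroethyl formate to the hydroxymethylene ester 3,5-bis(methoxymethoxy)-4-(3-methylbut-2-enyl)phenyl (Z)-3-hydroxy-2-(2,3,4-trimethoxyphenyl)prop-2-enoate F7 (enol tautomer of the α-formyl ester). F7 is condensed with dimethylamine and a little acetic acid in THF at rt to give 11.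

Step 8. What may go wrong: protonation of the prenyl alkene followed by ring closure onto O5 or O7, or addition of methanol or HCl across the alkene, competing with acetal cleavage. The fallback replaces Brønsted-acid solvolysis by a buffered silyl exchange, sets out from 14 and returns at 15. TMSOTf with 2,2′-bipyridyl in CH2Cl2 at 0 °C should convert both aryl MOM ethers into silyl ethers, giving 6-(3-methylbut-2-enyl)-3-(2,3,4-trimethoxyphenyl)-5,7-bis(trimethylsilyloxy)-4H-chromen-4-one F8, which is hydrolysed with water during work-up to give 15.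

Further compounds
F1 | step 7 | 2-[3,5-bis(methoxymethoxy)-4-(3-methylbut-2-enyl)phenoxy]oxane (racemic) | COCOc1cc(OC2CCCCO2)cc(OCOC)c1CC=C(C)C
F2 | step 7 | N-methoxy-N-methyl-2-(2,3,4-trimethoxyphenyl)acetamide | COc1ccc(CC(=O)N(C)OC)c(OC)c1OC
F3 | step 7 | [2,4-bis(methoxymethoxy)-3-(3-methylbut-2-enyl)-6-(oxan-2-yloxy)phenyl]lithium (racemic, not isolated) | [Li]c1c(OC2CCCCO2)cc(OCOC)c(CC=C(C)C)c1OCOC
F4 | step 7 | 1-[2,4-bis(methoxymethoxy)-3-(3-methylbut-2-enyl)-6-(oxan-2-yloxy)phenyl]-2-(2,3,4-trimethoxyphenyl)ethan-1-one (racemic) | COc1ccc(CC(=O)c2c(OC3CCCCO3)cc(OCOC)c(CC=C(C)C)c2OCOC)c(OC)c1OC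
F5 | step 7 | 1-[6-hydroxy-2,4-bis(methoxymethoxy)-3-(3-methylbut-2-enyl)phenyl]-2-(2,3,4-trimethoxyphenyl)ethan-1-one | COc1ccc(CC(=O)c2c(O)cc(OCOC)c(CC=C(C)C)c2OCOC)c(OC)c1OC
F6 | step 6 | lithium 1-[3,5-bis(methoxymethoxy)-4-(3-methylbut-2-enyl)phenoxy]-2-(2,3,4-trimethoxyphenyl)ethen-1-olate (enolate geometry not defined, not isolated) | COc1ccc(C=C(O[Li])Oc2cc(OCOC)c(CC=C(C)C)c(OCOC)c2)c(OC)c1OC
F7 | step 6 | 3,5-bis(methoxymethoxy)-4-(3-methylbut-2-enyl)phenyl (Z)-3-hydroxy-2-(2,3,4-trimethoxyphenyl)prop-2-enoate | O/C=C(/c1ccc(OC)c(OC)c1OC)C(=O)Oc1cc(OCOC)c(CC=C(C)C)c(OCOC)c1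
F8 | step 8 | 6-(3-methylbut-2-enyl)-3-(2,3,4-trimethoxyphenyl)-5,7-bis(trimethylsilyloxy)-4H-chromen-4-one | COc1ccc(-c2coc3cc(O[Si](C)(C)C)c(CC=C(C)C)c(O[Si](C)(C)C)c3c2=O)c(OC)c1OC
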